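Whatever leaves the starting material must stand as target, uncatalysed product or over-reaction product, so the four amounts add up to the charge, and the earlier runs report just two of them.

| setting | winter | dusk | beta | eta | alpha |
|---|---|---|---|---|---|
| starting material | 20 mM | 20 mM | 20 mM | 20 mM | 20 mM |
| free enzyme | 14 µM | 22 µM | 10 µM | 10 µM | 10 µM |
| temperature | 24 °C | 32 °C | 20 °C |  | 35 °C |
| remark | run made earlier | run made earlier |  | at 20 °C until 40 s, from then on at 35 °C |  |
| time |  |  | 2.0 min | 2.0 min | 2.0 min |

- winter (time / s: target / %, uncatalysed product / %): 10.0: 8.7, 2.9; 12.0: 12.1, 3.8; 20.0: 14.6, 8.4; 30.0: 21.5, 13.1; 40.0: 23.0, 12.2; 60.0: 29.5, 18.8; 80.0: 31.3, 20.3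
- dusk (time / s: target / %, uncatalysed product / %): 10.0: 15.0, 11.7; 12.0: 15.1, 12.5; 15.0: 15.1, 13.7; 20.0: 22.2, 17.7; 30.0: 23.8, 21.9; 40.0: 24.2, 24.1

(standard deviation of a reading: 1 percentage point)

- which flask leads in share of target in all that became target or uncatalysed product or over-reaction product ("all alike" within 1.5 percentage points) (beta / eta / alpha / all alike)
- share of target in all that became target or uncatalysed product or over-reaction product, beta
- share of target in all that became target or uncatalysed product or over-reaction product, eta
- share of target in all that became target or uncatalysed product or over-reaction product, alpha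

- what may be going on: free enzyme -> unfolded enzyme; starting material + free enzyme -> target + free enzyme; starting material -> uncatalysed product; target -> over-reaction product

Uncatalysed product forms at a rate proportional to the starting material present, so its slope reports what remains. In the winter run it climbs by 0.00420 s⁻¹ of the charge over the first 20.0 s and by 0.00144 s⁻¹ between 30.0 s and 80.0 s, so I read about 34.3% of the starting material left near 60.0 s. Adding the target and uncatalysed product read there leaves 17.4% unaccounted for, which I book as over-reaction product: target is lost while it is made.

If target is made steadily and lost with a first-order constant k, integrating the rate shows that the part of all target made still standing at time t, its survival fraction, is one minus exp(−kt), divided by kt, which lies near exp(−kt/2). The winter run opens at 0.00945 s⁻¹ of the charge, so at 40.0 s the survival fraction reads 60.8%, and k comes to 0.0249 s⁻¹. The opening slope of uncatalysed product is 2.79 times steeper in the dusk run, and I borrow that factor for target's loss, so its square root gives the loss constant of target at 20 °C, 0.0149 s⁻¹.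

Scaling the making to beta's enzyme charge, and setting its temperature effect aside, gives 0.00675 s⁻¹. Over 2.0 min that makes 81.0%, less than the charge, so steady making is tenable. Beta's survival fraction is 46.6%, and the opening split towards the enzyme's path, the selectivity, is 72.9%, so my own reckoning is 34.0% for beta. For alpha at 35 °C the same scaling puts the loss constant of target at 0.102 s⁻¹, higher than beta's; I have checked steady making for beta and not for alpha, so I give alpha no survival fraction, and since eta ends at that same temperature, I expect beta to lead, with eta between.

The forecast also names beta, but with 60%, 29% and 11% for beta, eta and alpha, and there we part, for it says “Over-reaction cannot be separated from enzyme death, so I assume it is small”.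

The flasks give 34.1% for beta, 1.80% for eta and 0.352% for alpha, with beta ahead.

    free enzyme → unfolded enzyme (k = 4.66 × 10⁻⁵ s⁻¹, Ea = 199 kJ mol⁻¹)
    starting material + free enzyme → target + free enzyme, rate k2*[starting material]*[free enzyme]/(1 + ([starting material]/Km2) + ([target]/Kp2)) (0.956 mM, 23.9 mM, k = 14700 L mol⁻¹ s⁻¹, Ea = 12.0 kJ mol⁻¹)
    starting material → uncatalysed product (k = 0.00316 s⁻¹, Ea = 85.0 kJ mol⁻¹)
    target → over-reaction product (k = 0.0155 s⁻¹, Ea = 79.0 kJ mol⁻¹)
    (constants at 20 °C)

At the asked time, beta holds 41.2% of over-reaction product against 31.0% of target, so 42.9% of the target made still stands, beside the 46.6% reckoned. For beta left until 80 s, the carried constant gives a survival fraction of 58.4%, and that flask's 29.0% of target and 22.2% of over-reaction product give 56.6%.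

Readings and results are simulated from invented constants; scatter was added.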